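**Leftover Z.** From the Z left over when G reaches zero I reckon what stands in this flask at the end.

| setting | teal | flask |
|---|---|---|
| G | 1 M | 0.50 M |
| Z | 0.45 M | 0.450 M |
| remark | run made earlier |  |
| time |  | 8.0 h |

teal run (percent of the G charged)

| time / min | J / % | Q / % |
|---|---|---|
| 8.00 | 12.6 | 12.4 |
| 12.0 | 11.4 | 28.1 |
| 20.0 | 7.1 | 55.4 |
| 25.0 | 4.3 | 69.8 |
| 40.0 | 0 | 89.3 |
| 60.0 | 0 | 91.0 |
| 90.0 | 1.7 | 88.5 |

(standard deviation of a reading: 1 percentage point)

- percentages count the G that a species holds: one Q counts as two
- solid, in amounts per volume of the solution: G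
- at the start none of G is in solution
- a reading or a percentage of J counts all its forms, free or not

- the J standing at 8.0 h, as a percentage of the G charged
- the Q standing at 8.0 h, as a percentage of the G charged

**Teal compared.** Teal and this flask hold the same Z, 0.450 M. Teal's Q reads 91.0% of its G at 60.0 min, which is 0.455 M of Q, about its Z charge, so I take each Q to hold two G and one Z: G + Z → J, then J + G → Q. Turning all Z into Q takes 0.900 M of G. Teal holds 1 M, more than that, and its J reads 0% at 40.0 min. This flask holds 0.50 M, less than that, so G is the limiting reagent and I expect J and Z to remain.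

**Selectivity factor.** Let s be the rate constant of J + G over that of G + Z; dissolved G cancels from the ratio of the two rates. At the top of J, making equals using, so s = [Z]/[J]. Teal's highest J reading, which I take as that top, gives s = 2.08, a reading that I round to 2.

**My reckoning.** All G as Q would leave 44.4% of Z. With s = 2 and Z charge c, J = c·x·(1 − x), and the G balance gives (1 − x)(2 − x) = G charge/c. So I get 33.3%: the leftover x, the fraction of charged Z unspent when G reaches zero. That makes J 20.0% and Q 80.0%.

**The forecast.** It reads s as 2.5 and says 19% J and 81% Q, adding “I lean slightly higher on J”.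

**Result.** This flask gives 22.6% J and 77.4% Q at 8.0 h.

    G ⇌ E, rate k1*(cs1 - [E]) while solid is left; crystals form when [E] > cs1 (solubility = 0.0750 M, k = 0.0113 s⁻¹)
    E + Z → J (k = 0.0624 M⁻¹ s⁻¹)
    E + J → Q (k = 0.128 M⁻¹ s⁻¹)
    2 G → X (k = 1.16 × 10⁻⁶ M⁻¹ s⁻¹)
    Z + J ⇌ D, settled at all times (K = 3.11 M⁻¹)

In this flask both already stand at 0.800 h, with G at 0%. In this flask free Z is 25% of its charge and D holds 5.92% of the G charged; counting one unspent Z in each D, the two make 31.9% of the Z charge, against x of 33.3%. In the neighbour flask with 0.30 M of G and the same Z, x comes to 54.3%, and free Z plus D, counted the same way, stand at 51.8% of the Z charge. For that neighbour flask x gives J 37.2%, and it holds 44.6%.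

(The runs are simulated with constants of no real substance, and the scatter is random.)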